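## Retrosynthetic overview

- Target ⇐ one-pot removal of two silyl ethers and a tert-butyl ester; the (E)-2-methylbut-2-enoate arm ⇐ Wittig olefination of a CH2CHO unit on C6; the C1 ketone ⇐ Nef reaction of a ring nitro group; C3–CH2OH ⇐ reduction of a C3 ester.
- The only ring is closed in one operation: C1–C2 by conjugate addition of a nitronate (acyl-anion equivalent of the ketone carbon) to the β-carbon of an enynoate, then C3–C4 by intramolecular aldol addition of the resulting allenoate to an α-silyloxy aldehyde (sets C4).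
- The γ-nitroaldehyde (C4–C5–C6–C1) ⇐ organocatalytic Michael addition of silyloxyacetaldehyde to a nitroalkene (sets C5 and C6).
- The enynoate ⇐ Sonogashira coupling of methyl propiolate with an (E)-iodoalkene built from (R)-propylene oxide and but-1-yne (side-chain carbinol centre).

Assumption: the enamine of the silyloxyacetaldehyde reacts with the same topicity as alkyl aldehydes (E-enamine, attack anti to the CPh2OSiMe3 group); if the sense were opposite, the (S)-catalyst is used in step 7 and nothing else changes.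

Ring positions are labelled as in the target cyclohexenone: C1 ketone carbon, C2 alkenyl-bearing, C3 CH2OH-bearing, C4 and C5 carbinol carbons, C6 carbon carrying the acid side chain.

## Route

Step 1
Reactants: 1 (R)-2-methyloxirane; 2 but-1-yne
Product: 3 (R)-hept-4-yn-2-ol
Conditions: n-BuLi, THF, −78 °C; then 1, DMPU, −78 °C to rt
Reagents that add atoms: none
Why: SN2 opening of the epoxide at its CH2 terminus by lithium but-1-ynide (epoxide alkynylation) leaves the (R) carbinol centre untouched.

Step 2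
Reactants: 3 (R)-hept-4-yn-2-ol
Product: 4 (R)-hept-6-yn-2-ol
Conditions: KH, H2N(CH2)3NH2, 0 °C to rt; H2O
Reagents that add atoms: none
Why: Alkyne zipper reaction: potassium 3-aminopropylamide walks the triple bond to the chain end, where it is trapped as the acetylide, and the alkoxide-bearing stereocentre is not epimerised.

Step 3
Reactants: 4 (R)-hept-6-yn-2-ol
Product: 5 (R)-tert-butyl(hept-6-yn-2-yloxy)dimethylsilane
Conditions: TBSCl, imidazole, DMF, rt
Reagents that add atoms: tert-butyldimethylsilyl chloride (TBSCl), CC(C)(C)[Si](C)(C)Cl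
Why: Imidazole-promoted silylation of the secondary alcohol, so that the OH cannot add to the propiolate and ynoate acceptors used later.

Step 4
Reactants: 5 (R)-tert-butyl(hept-6-yn-2-yloxy)dimethylsilane
Product: 7 (R,E)-tert-butyl[(7-iodohept-6-en-2-yl)oxy]dimethylsilane, via alkenylzirconocene chloride 6 (not isolated)
Conditions: Cp2Zr(H)Cl, THF, rt; then I2, 0 °C
Reagents that add atoms: iodine (I2), II
Why: syn-Hydrozirconation puts zirconium on the terminal carbon and iodinolysis with retention gives the (E)-1-iodoalkene.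

Step 5
Reactants: 7 (R,E)-iodoalkene; 8 methyl propiolate
Product: 9 methyl (4E,9R)-9-(tert-butyldimethylsilyloxy)dec-4-en-2-ynoate
Conditions: Pd(PPh3)2Cl2 (2 mol %), CuI (4 mol %), K2CO3, THF, rt
Reagents that add atoms: none
Why: Sonogashira coupling retains the (E) geometry, and K2CO3 in place of an amine base avoids conjugate addition to the propiolate.

Step 6
Reactants: 10 4,4-diethoxybut-1-ene
Product: 11 (E)-4,4-diethoxy-1-nitrobut-1-ene
Conditions: AgNO2 (3 equiv), TEMPO (0.4 equiv), ClCH2CH2Cl, 70 °C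
Reagents that add atoms: silver nitrite (AgNO2), [Ag+].[O-]N=O
Why: Radical nitration of a terminal alkene (NO2 radical addition, then TEMPO-mediated loss of the β-hydrogen) gives the (E)-nitroalkene under neutral conditions that spare the acetal.

Step 7
Reactants: 11 (E)-4,4-diethoxy-1-nitrobut-1-ene; 12 2-(tert-butyldimethylsilyloxy)acetaldehyde
Product: 13 (2S,3R)-2-(tert-butyldimethylsilyloxy)-5,5-diethoxy-3-(nitromethyl)pentanal
Conditions: 12 (2 equiv), (R)-2-[diphenyl(trimethylsilyloxy)methyl]pyrrolidine (10 mol %), ClCH2CO2H (20 mol %), CH2Cl2, rt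
Reagents that add atoms: none
Why: Diarylprolinol silyl ether enamine catalysis (asymmetric Michael addition of an aldehyde to a nitroalkene): the E-enamine of 12 is shielded on one face by the CPh2OSiMe3 group and adds through the synclinal transition state to give the syn adduct, which fixes C5 (S) and C6 (R at this stage) so that their substituents end up trans on the ring.

Step 8
Reactants: 13 γ-nitroaldehyde; 9 enynoate
Product: 14 methyl (4R,5S,6R)-5-(tert-butyldimethylsilyloxy)-4-(2,2-diethoxyethyl)-6-hydroxy-3-nitro-2-[(1E,6R)-6-(tert-butyldimethylsilyloxy)hept-1-enyl]cyclohex-1-ene-1-carboxylate (mixture of epimers at the nitro carbon)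
Conditions: Cs2CO3 (1.2 equiv), MeCN, −20 to 0 °C; AcOH quench
Reagents that add atoms: none
Why: Proposed new method: Cs2CO3 deprotonates the CH2NO2 group of 13 and the nitronate (an acyl-anion equivalent for C1) adds to the β-carbon of ynoate 9 (C1–C2 bond), after which the allenoate α-carbon closes the six-membered ring by intramolecular aldol addition to the α-silyloxy aldehyde (C3–C4 bond); the new C4–OH is set cis to C5–OTBS by polar Felkin–Anh attack in a chair-like transition state with the C5 and C6 substituents equatorial (the reversible aldol also favours this axial, hydrogen-bonded OH), and the closest known reactions are the carbonate-mediated nitro-Michael/Horner–Wadsworth–Emmons annulation of γ-nitroaldehydes with vinylphosphonates and domino Michael/aldol (Morita–Baylis–Hillman-type) reactions of alkynoates and alkynals.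

Step 9
Reactants: 14 nitrocyclohexene ester
Product: 15 (1R,5R,6S)-6-(tert-butyldimethylsilyloxy)-5-(2,2-diethoxyethyl)-2-(hydroxymethyl)-4-nitro-3-[(1E,6R)-6-(tert-butyldimethylsilyloxy)hept-1-enyl]cyclohex-2-en-1-ol (mixture of epimers at the nitro carbon)
Conditions: i-Bu2AlH (5 equiv), CH2Cl2, −78 to −40 °C; aq. KNaC4H4O6 (potassium sodium tartrate)
Reagents that add atoms: none
Why: i-Bu2AlH reduces the conjugated ester 1,2 to the allylic alcohol while C1 is still a nitro carbon, so no ketone can compete; the nitro group, acetal and silyl ethers are inert at low temperature, and the OH and acidic C–H only consume extra hydride.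

Step 10
Reactants: 15 nitro diol
Product: 16 (4R,5S,6S)-5-(tert-butyldimethylsilyloxy)-6-(2,2-diethoxyethyl)-4-hydroxy-3-(hydroxymethyl)-2-[(1E,6R)-6-(tert-butyldimethylsilyloxy)hept-1-enyl]cyclohex-2-en-1-one
Conditions: K2CO3 (3 equiv), MeOH/H2O, 0 °C; then KHSO5 (as 2KHSO5·KHSO4·K2SO4), 0 °C
Reagents that add atoms: potassium peroxymonosulfate (KHSO5), [K+].[O-]S(=O)(=O)OO
Why: Oxidative Nef reaction: the allylic nitronate is hydroxylated at C1 by peroxymonosulfate and expels nitrite, which unveils the C1 ketone in conjugation with C2=C3; C6, now α to the ketone, sits in (or equilibrates to) the favoured arrangement trans to C5–OTBS (the descriptor at C6 changes from R to S only because C1 gains priority).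

Step 11
Reactants: 16 enone acetal; 17 tert-butyl 2-(triphenyl-λ5-phosphanylidene)propanoate
Product: 19 tert-butyl (2E)-4-[(1S,5R,6S)-6-(tert-butyldimethylsilyloxy)-5-hydroxy-4-(hydroxymethyl)-2-oxo-3-[(1E,6R)-6-(tert-butyldimethylsilyloxy)hept-1-enyl]cyclohex-3-en-1-yl]-2-methylbut-2-enoate, via aldehyde 18 (not isolated)
Conditions: PPTS (0.2 equiv), acetone/H2O (5:1), 40 °C; solvent switch to CH2Cl2; 17 (1.8 equiv), rt
Reagents that add atoms: none
Why: Mild acid hydrolysis of the diethyl acetal followed by Wittig olefination with a stabilised α-methyl ylide gives the trisubstituted (E)-enoate, and the hindered conjugated ketone does not react with the ylide.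

Step 12
Reactants: 19 bis-silyl tert-butyl ester
Product: 20 pestallic acid O
Conditions: CF3CO2H/CH2Cl2/H2O (5:5:1), 0 °C to rt
Reagents that add atoms: none
Why: Acidolysis cleaves both TBS ethers and the tert-butyl ester (loss of isobutene) in one operation without touching any stereocentre.

## Compound list

1 | (R)-2-methyloxirane ((R)-propylene oxide) | C[C@@H]1CO1 | starting material
2 | but-1-yne | CCC#C | starting material
3 | (R)-hept-4-yn-2-ol | CCC#CC[C@@H](C)O | intermediate
4 | (R)-hept-6-yn-2-ol | C#CCCC[C@@H](C)O | intermediate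
5 | (R)-tert-butyl(hept-6-yn-2-yloxy)dimethylsilane | C#CCCC[C@@H](C)O[Si](C)(C)C(C)(C)C | intermediate
6 | chloro[(1E,6R)-6-(tert-butyldimethylsilyloxy)hept-1-enyl]bis(cyclopentadienyl)zirconium | Cl[Zr](C1C=CC=C1)(C1C=CC=C1)/C=C/CCC[C@@H](C)O[Si](C)(C)C(C)(C)C | intermediate
7 | (R,E)-tert-butyl[(7-iodohept-6-en-2-yl)oxy]dimethylsilane | I/C=C/CCC[C@@H](C)O[Si](C)(C)C(C)(C)C | intermediate
8 | methyl propiolate (methyl prop-2-ynoate) | C#CC(=O)OC | starting material
9 | methyl (4E,9R)-9-(tert-butyldimethylsilyloxy)dec-4-en-2-ynoate | COC(=O)C#C/C=C/CCC[C@@H](C)O[Si](C)(C)C(C)(C)C | intermediate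
10 | 4,4-diethoxybut-1-ene (but-3-enal diethyl acetal) | C=CCC(OCC)OCC | starting material
11 | (E)-4,4-diethoxy-1-nitrobut-1-ene | CCOC(OCC)C/C=C/[N+](=O)[O-] | intermediate
12 | 2-(tert-butyldimethylsilyloxy)acetaldehyde | O=CCO[Si](C)(C)C(C)(C)C | starting material
13 | (2S,3R)-2-(tert-butyldimethylsilyloxy)-5,5-diethoxy-3-(nitromethyl)pentanal | O=C[C@@H](O[Si](C)(C)C(C)(C)C)[C@@H](C[N+](=O)[O-])CC(OCC)OCC | intermediate
14 | methyl (4R,5S,6R)-5-(tert-butyldimethylsilyloxy)-4-(2,2-diethoxyethyl)-6-hydroxy-3-nitro-2-[(1E,6R)-6-(tert-butyldimethylsilyloxy)hept-1-enyl]cyclohex-1-ene-1-carboxylate, epimers at the nitro carbon | CCOC(OCC)C[C@@H]1C([N+](=O)[O-])C(/C=C/CCC[C@@H](C)O[Si](C)(C)C(C)(C)C)=C(C(=O)OC)[C@@H](O)[C@H]1O[Si](C)(C)C(C)(C)C | intermediate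
15 | (1R,5R,6S)-6-(tert-butyldimethylsilyloxy)-5-(2,2-diethoxyethyl)-2-(hydroxymethyl)-4-nitro-3-[(1E,6R)-6-(tert-butyldimethylsilyloxy)hept-1-enyl]cyclohex-2-en-1-ol, epimers at the nitro carbon | CCOC(OCC)C[C@@H]1C([N+](=O)[O-])C(/C=C/CCC[C@@H](C)O[Si](C)(C)C(C)(C)C)=C(CO)[C@@H](O)[C@H]1O[Si](C)(C)C(C)(C)C | intermediate
16 | (4R,5S,6S)-5-(tert-butyldimethylsilyloxy)-6-(2,2-diethoxyethyl)-4-hydroxy-3-(hydroxymethyl)-2-[(1E,6R)-6-(tert-butyldimethylsilyloxy)hept-1-enyl]cyclohex-2-en-1-one | CCOC(OCC)C[C@@H]1C(=O)C(/C=C/CCC[C@@H](C)O[Si](C)(C)C(C)(C)C)=C(CO)[C@@H](O)[C@H]1O[Si](C)(C)C(C)(C)C | intermediate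
17 | tert-butyl 2-(triphenyl-λ5-phosphanylidene)propanoate | CC(C(=O)OC(C)(C)C)=P(c1ccccc1)(c1ccccc1)c1ccccc1 | starting material
18 | 2-[(1S,5R,6S)-6-(tert-butyldimethylsilyloxy)-5-hydroxy-4-(hydroxymethyl)-2-oxo-3-[(1E,6R)-6-(tert-butyldimethylsilyloxy)hept-1-enyl]cyclohex-3-en-1-yl]acetaldehyde | O=CC[C@@H]1C(=O)C(/C=C/CCC[C@@H](C)O[Si](C)(C)C(C)(C)C)=C(CO)[C@@H](O)[C@H]1O[Si](C)(C)C(C)(C)C | intermediate
19 | tert-butyl (2E)-4-[(1S,5R,6S)-6-(tert-butyldimethylsilyloxy)-5-hydroxy-4-(hydroxymethyl)-2-oxo-3-[(1E,6R)-6-(tert-butyldimethylsilyloxy)hept-1-enyl]cyclohex-3-en-1-yl]-2-methylbut-2-enoate | C/C(=C\C[C@@H]1C(=O)C(/C=C/CCC[C@@H](C)O[Si](C)(C)C(C)(C)C)=C(CO)[C@@H](O)[C@H]1O[Si](C)(C)C(C)(C)C)C(=O)OC(C)(C)C | intermediate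
20 | pestallic acid O, (2E)-4-[(1S,5R,6S)-5,6-dihydroxy-3-[(1E,6R)-6-hydroxyhept-1-enyl]-4-(hydroxymethyl)-2-oxocyclohex-3-en-1-yl]-2-methylbut-2-enoic acid | C/C(=C\C[C@@H]1C(=O)C(/C=C/CCC[C@@H](C)O)=C(CO)[C@@H](O)[C@H]1O)C(=O)O | target

## Step count and risks

Total step count: 12. Longest linear sequence: 10 steps (steps 1–5, then 8–12); steps 6–7 make the second fragment.

Most likely to fail, first: step 8. The one-pot annulation is untested; the nitronate may add twice, the aldehyde of 13 may epimerise at C5 before ring closure, or the product may lose water and silanol towards an arene. The fallback sets out from 13 (with 9) and makes the two ring bonds in the reverse order. MgI2 in CH2Cl2 at −20 °C effects an iodo-aldol (halo-Morita–Baylis–Hillman) reaction in which iodide adds to the β-carbon of 9 and the magnesium allenoate adds to the aldehyde of 13 under Felkin control, giving the β-iodo-α-(hydroxyalkyl) dienoate F1. Treatment of F1 with Cs2CO3 in MeCN generates the nitronate, which closes the ring by intramolecular addition–elimination at the iodine-bearing carbon (again the C1–C2 bond from the nitronate). This comes back to the route at 14.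

Second: step 10. The delocalised nitronate may be oxidised at C3 instead of C1, or the base may trigger loss of the C5 silyloxy group. The fallback sets out from 15 and avoids both base and oxidant. SnCl2·2H2O, PhSH and Et3N in MeCN reduce the secondary nitro group to the conjugated ketoxime F2, which is then cleaved with aqueous TiCl3 buffered with NH4OAc. This comes back to the route at 16.

Third: step 12. The β-hydroxy enone may dehydrate and aromatise in trifluoroacetic acid. The fallback sets out from 16 and brings the acid in by oxidation, so that no ester has to be cleaved. The acetal is hydrolysed as in step 11 and aldehyde 18 is condensed with commercial 2-(triphenyl-λ5-phosphanylidene)propanal to give the (E)-enal F3. Pinnick oxidation (NaClO2, NaH2PO4, 2-methylbut-2-ene, t-BuOH/H2O) gives the bis-silyl acid F4, and the two TBS ethers are then removed with HF·pyridine in THF/pyridine at 0 °C. This comes back to the route at 20.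

## Further compounds

F1 | step 8 | methyl (4E,9R)-9-(tert-butyldimethylsilyloxy)-2-[(1R,2S,3R)-2-(tert-butyldimethylsilyloxy)-5,5-diethoxy-1-hydroxy-3-(nitromethyl)pentyl]-3-iododeca-2,4-dienoate (C2=C3 isomers) | COC(=O)C(=C(I)/C=C/CCC[C@@H](C)O[Si](C)(C)C(C)(C)C)[C@@H](O)[C@@H](O[Si](C)(C)C(C)(C)C)[C@@H](C[N+](=O)[O-])CC(OCC)OCC
F2 | step 10 | (4R,5S,6R)-5-(tert-butyldimethylsilyloxy)-6-(2,2-diethoxyethyl)-4-hydroxy-3-(hydroxymethyl)-2-[(1E,6R)-6-(tert-butyldimethylsilyloxy)hept-1-enyl]cyclohex-2-en-1-one oxime | CCOC(OCC)C[C@@H]1C(=NO)C(/C=C/CCC[C@@H](C)O[Si](C)(C)C(C)(C)C)=C(CO)[C@@H](O)[C@H]1O[Si](C)(C)C(C)(C)C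
F3 | step 12 | (2E)-4-[(1S,5R,6S)-6-(tert-butyldimethylsilyloxy)-5-hydroxy-4-(hydroxymethyl)-2-oxo-3-[(1E,6R)-6-(tert-butyldimethylsilyloxy)hept-1-enyl]cyclohex-3-en-1-yl]-2-methylbut-2-enal | C/C(=C\C[C@@H]1C(=O)C(/C=C/CCC[C@@H](C)O[Si](C)(C)C(C)(C)C)=C(CO)[C@@H](O)[C@H]1O[Si](C)(C)C(C)(C)C)C=O
F4 | step 12 | (2E)-4-[(1S,5R,6S)-6-(tert-butyldimethylsilyloxy)-5-hydroxy-4-(hydroxymethyl)-2-oxo-3-[(1E,6R)-6-(tert-butyldimethylsilyloxy)hept-1-enyl]cyclohex-3-en-1-yl]-2-methylbut-2-enoic acid | C/C(=C\C[C@@H]1C(=O)C(/C=C/CCC[C@@H](C)O[Si](C)(C)C(C)(C)C)=C(CO)[C@@H](O)[C@H]1O[Si](C)(C)C(C)(C)C)C(=O)O
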